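**Retrosynthetic overview**
1. The only ring, the cyclopentene, is closed last by ring-closing metathesis across C3=C4, which gives the target directly from the acyclic meso diene 13 without protecting groups.
2. Enabling feature: C3=C4 is an unsubstituted cis CH=CH inside the five-membered ring, flanked by the acetoxy carbons C2 and C5, which both hang from the fully substituted C1. Cutting it leaves a hepta-1,6-diene whose two vinyl arms are geminal on C1 and related by the mirror plane through C1.
3. The C1–C(=O) bond at the fully substituted carbon comes from a three-component union of meso dienone 7, CO and decyllithium; Felkin–Anh control from both silyloxy centres sets C1.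
4. Dienone 7 comes from xylitol: its C2 and C4 oxygens (1,3-syn) become C2–O and C5–O of the target, and two-directional oxidation/Wittig adds both vinyl groups.
5. Ring order: a temporary 1,3-dioxane (benzylidene) ring is made first and removed again; the carbocycle is formed in the last step.

Key step: step 9

Remark: the target is a meso compound, (1r,2R,5S): both acetoxy groups and the undecanoyl group lie on one face of the ring and the tertiary hydroxyl on the other, so every intermediate is achiral and no enantiocontrol is needed.

**Route**

Step 1
Reactants: 1 xylitol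
Product: 2 2,4-O-benzylidenexylitol (all-cis 4,6-bis(hydroxymethyl)-2-phenyl-1,3-dioxan-5-ol; phenyl and both CH2OH equatorial, 5-OH axial)
Conditions: PhCH(OMe)2 (1.05 equiv), CSA (cat.), DMF, 50 °C, reduced pressure
Reagents that add atoms: benzaldehyde dimethyl acetal, COC(OC)c1ccccc1
Why: Acid-catalysed transacetalisation under thermodynamic control should select the 1,3-syn 2,4-diol, because only this 1,3-dioxane carries phenyl and both CH2OH groups equatorial with the 3-OH axial; the acetal carbon takes the equatorial-phenyl configuration by equilibration.

Step 2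
Reactants: 2 2,4-O-benzylidenexylitol
Product: 3 all-cis 5-hydroxy-2-phenyl-1,3-dioxane-4,6-dicarbaldehyde
Conditions: TEMPO (0.2 equiv), PhI(OAc)2 (2.3 equiv), CH2Cl2/MeCN, rt
Reagents that add atoms: none
Why: Oxoammonium (TEMPO) oxidation is selective for the two primary alcohols over the hindered axial secondary one and should stop at the aldehyde in the absence of water.

Step 3
Reactants: 3 all-cis 5-hydroxy-2-phenyl-1,3-dioxane-4,6-dicarbaldehyde
Product: 4 all-cis 2-phenyl-4,6-divinyl-1,3-dioxan-5-ol
Conditions: Ph3PCH3Br (5 equiv), KOtBu (4.8 equiv), THF, 0 °C to rt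
Reagents that add atoms: methyltriphenylphosphonium bromide, C[P+](c1ccccc1)(c1ccccc1)c1ccccc1.[Br-]
Why: Two-directional Wittig methylenation; the excess ylide tolerates the free hydroxyl as its alkoxide, and any epimerisation at the α-carbons is expected to return to the favoured cis-diequatorial aldehyde before olefination.

Step 4
Reactants: 4 all-cis 2-phenyl-4,6-divinyl-1,3-dioxan-5-ol
Product: 5 (3R,4r,5S)-hepta-1,6-diene-3,4,5-triol (meso, xylo: 3,4-syn and 4,5-syn)
Conditions: AcOH/H2O 4:1, 45 °C
Reagents that add atoms: none
Why: Mild acid hydrolysis of the benzylidene acetal; the simple secondary allylic alcohols do not ionise under these conditions, so the three stereocentres inherited from xylitol are kept.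

Step 5
Reactants: 5 (3R,4r,5S)-hepta-1,6-diene-3,4,5-triol
Product: 6 meso 3,5-bis(tert-butyldimethylsilyloxy)hepta-1,6-dien-4-ol (xylo)
Conditions: TBSCl (2.1 equiv), imidazole, DMF, 0 °C
Reagents that add atoms: tert-butyldimethylsilyl chloride, CC(C)(C)[Si](C)(C)Cl
Why: Silylation under steric control should take the two flanking allylic hydroxyls, because the central hydroxyl sits between two branched carbinol carbons and becomes more shielded after the first silyl group is on.

Step 6
Reactants: 6 meso 3,5-bis(tert-butyldimethylsilyloxy)hepta-1,6-dien-4-ol
Product: 7 (3R,5S)-3,5-bis(tert-butyldimethylsilyloxy)hepta-1,6-dien-4-one (meso)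
Conditions: Dess–Martin periodinane (1.3 equiv), pyridine, CH2Cl2, 0 °C
Reagents that add atoms: none
Why: Dess–Martin oxidation is non-basic, so the doubly activated α-hydrogens (allylic and α-silyloxy) are not removed and the meso relation of the two α-centres should survive.

Step 7
Reactants: 7 (3R,5S)-3,5-bis(tert-butyldimethylsilyloxy)hepta-1,6-dien-4-one; 8 1-bromodecane
Product: 11 1-[3,5-bis(tert-butyldimethylsilyloxy)-4-hydroxyhepta-1,6-dien-4-yl]undecan-1-one (meso, xylo: 4-OH syn to both silyloxy groups in the zigzag drawing), via decyllithium 9 (not isolated), via undecanoyllithium 10 (not isolated)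
Conditions: 8, Li, Et2O, 0 °C; added slowly to 7 in THF/Et2O/pentane 4:4:1 saturated with CO (1 atm), −110 °C; AcOH quench at −110 °C
Reagents that add atoms: carbon monoxide, [C-]#[O+]
Why: Direct nucleophilic acylation: decyllithium takes up CO at −110 °C to give the acyllithium, which is trapped at once by the non-chelating bis-silyloxy ketone; in the polar Felkin–Anh arrangement both C–OSi bonds lie anti to the incoming nucleophile (vinyl inside, H outside), the two α-centres of the meso ketone reinforce each other, and the new tertiary carbinol oxygen should end up syn to both silyloxy groups, which is the configuration of C1 in the target.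

Step 8
Reactants: 11 1-[3,5-bis(tert-butyldimethylsilyloxy)-4-hydroxyhepta-1,6-dien-4-yl]undecan-1-one
Product: 13 4-hydroxy-4-undecanoylhepta-1,6-diene-3,5-diyl diacetate (meso, xylo), via triol ketone 12 (not isolated)
Conditions: HF·pyridine, THF/pyridine, 0 °C to rt; concentrate; then Ac2O, pyridine, rt (no DMAP)
Reagents that add atoms: acetic anhydride, CC(=O)OC(C)=O
Why: Fluoride desilylation under buffered, non-basic conditions avoids retro-aldol cleavage of the β-hydroxy ketone, and the following acetylation should take only the two secondary allylic hydroxyls, since the hindered tertiary α-ketol hydroxyl is inert without an acyl-transfer catalyst.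

Step 9
Reactants: 13 4-hydroxy-4-undecanoylhepta-1,6-diene-3,5-diyl diacetate
Product: 14 (1r,2R,5S)-1-hydroxy-1-undecanoylcyclopent-3-ene-2,5-diyl diacetate (target; acetoxy groups cis to each other and to the acyl group, OH trans)
Conditions: second-generation Grubbs catalyst RuCl2(=CHPh)(H2IMes)(PCy3) (5 mol %), CH2Cl2 (5 mM), 40 °C
Reagents that add atoms: none
Why: Ring-closing olefin metathesis: the ruthenium benzylidene exchanges onto one terminal vinyl group, the new alkylidene adds across the second vinyl group to a ruthenacyclobutane, and cycloreversion releases the ring C3=C4 bond and ethylene, whose loss makes the closure irreversible. The closest known reaction type is the RCM of 3,5-dioxygenated hepta-1,6-dienes (for example sugar-derived dienes) to cyclopentenols and their esters. The one ring of the target, the five-membered carbocycle, is closed in the 1,6-diene-to-cyclopentene mode, which can only give the cis ring alkene. No stereocentre is formed: C2, C1 and C5 are carried unchanged from 13, and because the closure joins the two mirror-related arms of a meso diene, the product should be the meso target itself. The step needs ring closure to win over intermolecular metathesis and over Ru–H olefin migration towards enol acetates; the fully substituted C1 between the two arms (gem-disubstituent effect), high dilution and the fast five-ring closure should secure this, and the esters, the ketone and the hindered tertiary alcohol are tolerated by the catalyst.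

**Compound list**
1 | xylitol | OC[C@H](O)[C@@H](O)[C@H](O)CO | starting material
2 | 2,4-O-benzylidenexylitol (all-cis 4,6-bis(hydroxymethyl)-2-phenyl-1,3-dioxan-5-ol) | OC[C@@H]1O[C@H](c2ccccc2)O[C@H](CO)[C@@H]1O | intermediate
3 | all-cis 5-hydroxy-2-phenyl-1,3-dioxane-4,6-dicarbaldehyde | O=C[C@@H]1O[C@H](c2ccccc2)O[C@H](C=O)[C@@H]1O | intermediate
4 | all-cis 2-phenyl-4,6-divinyl-1,3-dioxan-5-ol | C=C[C@@H]1O[C@H](c2ccccc2)O[C@H](C=C)[C@@H]1O | intermediate
5 | (3R,4r,5S)-hepta-1,6-diene-3,4,5-triol (meso, xylo) | C=C[C@H](O)[C@@H](O)[C@H](O)C=C | intermediate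
6 | meso 3,5-bis(tert-butyldimethylsilyloxy)hepta-1,6-dien-4-ol (xylo) | C=C[C@H](O[Si](C)(C)C(C)(C)C)[C@@H](O)[C@H](O[Si](C)(C)C(C)(C)C)C=C | intermediate
7 | (3R,5S)-3,5-bis(tert-butyldimethylsilyloxy)hepta-1,6-dien-4-one (meso) | C=C[C@H](O[Si](C)(C)C(C)(C)C)C(=O)[C@H](O[Si](C)(C)C(C)(C)C)C=C | intermediate
8 | 1-bromodecane | CCCCCCCCCCBr | starting material
9 | decyllithium | [Li]CCCCCCCCCC | intermediate
10 | undecanoyllithium | [Li]C(=O)CCCCCCCCCC | intermediate
11 | 1-[3,5-bis(tert-butyldimethylsilyloxy)-4-hydroxyhepta-1,6-dien-4-yl]undecan-1-one (meso, xylo) | C=C[C@H](O[Si](C)(C)C(C)(C)C)[C@@](C(=O)CCCCCCCCCC)(O)[C@H](O[Si](C)(C)C(C)(C)C)C=C | intermediate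
12 | 1-(3,4,5-trihydroxyhepta-1,6-dien-4-yl)undecan-1-one (meso, xylo; triol ketone) | C=C[C@H](O)[C@@](C(=O)CCCCCCCCCC)(O)[C@H](O)C=C | intermediate
13 | 4-hydroxy-4-undecanoylhepta-1,6-diene-3,5-diyl diacetate (meso, xylo) | C=C[C@H](OC(C)=O)[C@@](C(=O)CCCCCCCCCC)(O)[C@H](OC(C)=O)C=C | intermediate
14 | (1r,2R,5S)-1-hydroxy-1-undecanoylcyclopent-3-ene-2,5-diyl diacetate | CCCCCCCCCCC(=O)[C@@]1(O)[C@@H](OC(C)=O)C=C[C@H]1OC(C)=O | target

**Step count and risks**

Total step count: 9. Longest linear sequence: 9 steps (xylitol 1 to target 14); decyllithium is made from 8 inside step 7.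

Steps most likely to fail:

1. Step 7. Facial selectivity in the addition may be low, or the organolithium may remove one of the doubly activated α-hydrogens of 7 (enolisation followed by conjugation), or add directly before it has taken up CO.

2. Step 5. Silylation may not discriminate well enough between the flanking and the central hydroxyl, and silyl migration under the basic conditions can scramble the pattern. The fallback replaces steric discrimination by the acetal already present and sets out from dioxanol 4, whose only free hydroxyl is the central one. NaH/4-methoxybenzyl chloride gives the 5-O-(4-methoxybenzyl) ether of 4 F1; aqueous AcOH removes the benzylidene acetal to give 4-O-(4-methoxybenzyl)hepta-1,6-diene-3,5-diol F2; TBSCl/imidazole gives the 3,5-bis(silyl) 4-O-(4-methoxybenzyl) ether F3; DDQ in wet CH2Cl2 removes the benzyl-type ether. The fallback comes back to the route at 6.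

3. Step 3. The dialdehyde 3 may sit as hydrates or oligomeric hemiacetals that react sluggishly, and the basic ylide may epimerise an α-centre before olefination or trigger β-elimination of the 5-oxygen. The fallback avoids the aldehyde oxidation level and sets out from xylitol 1. TsCl/pyridine at −20 °C should give 1,5-di-O-tosylxylitol F4; K2CO3/MeOH closes both terminal epoxides to 1,2:4,5-dianhydroxylitol F5; excess dimethylsulfonium methylide (Me3S+ I−, n-BuLi, THF, −10 °C to rt) opens each terminal epoxide with one-carbon homologation to the allylic alcohol. The fallback comes back to the route at triol 5.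

**Further compounds**
F1 | step 5 | all-cis 5-(4-methoxybenzyloxy)-2-phenyl-4,6-divinyl-1,3-dioxane | C=C[C@@H]1O[C@H](c2ccccc2)O[C@H](C=C)[C@@H]1OCc1ccc(OC)cc1
F2 | step 5 | meso 4-(4-methoxybenzyloxy)hepta-1,6-diene-3,5-diol (xylo) | C=C[C@H](O)[C@@H](OCc1ccc(OC)cc1)[C@H](O)C=C
F3 | step 5 | meso 3,5-bis(tert-butyldimethylsilyloxy)-4-(4-methoxybenzyloxy)hepta-1,6-diene (xylo) | C=C[C@H](O[Si](C)(C)C(C)(C)C)[C@@H](OCc1ccc(OC)cc1)[C@H](O[Si](C)(C)C(C)(C)C)C=C
F4 | step 3 | 1,5-di-O-tosylxylitol | Cc1ccc(cc1)S(=O)(=O)OC[C@H](O)[C@@H](O)[C@H](O)COS(=O)(=O)c1ccc(C)cc1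
F5 | step 3 | 1,2:4,5-dianhydroxylitol | C1O[C@@H]1[C@@H](O)[C@H]1CO1
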